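## Structural features

The target is a cembranolide: a 14-membered carbocycle (C1–C14) with an α-methylene-γ-butyrolactone (O–C14–C1–C15–C16, C15=C17) fused cis across C1–C14. Four contiguous stereocentres lie along one edge, C12 (methyl), C13 (acetate), C14 (lactone oxygen) and C1, with methyl, acetoxy and lactone oxygen all syn in the extended chain. One methylene (C2) further on is a trisubstituted oxirane C3–C4 with C2 and C5 trans (3R,4R) and methyl C18 on C4. Two methylenes beyond that is the allylic alcohol C7 (S) beside the exocyclic alkene C8=C19. The three stereochemical regions (C12–C1, C3/C4, C7) are separated by CH2 groups, so none can reliably direct another, and the large ring gives no dependable facial bias for a late epoxidation or reduction. Fragile groups are the conjugate-acceptor methylene lactone, the acid-labile oxirane, the acetate next to a lactone and the allylic alcohol. The real difficulty is to set C3/C4 and C7 in open-chain precursors and then close the ring without disturbing them. The key step exploits that C4 is a fully substituted oxirane carbon (C18, C3, C5, O) next to the methine C3: C4 can be a methyl ketone and C3 can carry chlorine, so adding C5 and displacing chloride makes bond C4–C5 and the oxirane ring together.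

## Logic of the disconnections

36 ⇒ 35 ⇒ 34 ⇒ 33. The O7–Si bond, the acetyl C–O13 bond and the O13–Si bond are handled last. The free allylic alcohol and the acetate would not survive enolate chemistry, so two silyl ethers of different lability stand in for them. The gain is that 33 carries only robust ethers. The demand is that the triethylsilyl ether leaves before the tert-butyldimethylsilyl ether, and that both fluoride steps spare oxirane, acetate and methylene lactone.

33 ⇒ 30. The C15=C17 bond is cut. The Michael acceptor would not survive hydroboration, organometallic addition or palladium chemistry, so it is added after all of them. The gain is a plain lactone in 30. The demand is clean enolisation at C15 beside the oxirane.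

30 ⇒ 28 (through 29). The ring bond C8–C9 is cut. It is an sp2–sp3 bond next to the exocyclic methylene and remote from every stereocentre, so a B-alkyl Suzuki closure cannot scramble anything. The gain is an open chain. The demand is that hydroboration takes only the monosubstituted alkene and that ring closure outruns oligomerisation.

28 ⇒ 27. The C8–I bond is traced back to a C8–Si bond. A vinyl iodide cannot pass through Grignard formation, a vinylsilane can. The demand is ipso-substitution at C8 without touching the terminal alkene or the oxirane.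

27 ⇒ 17 + 23 (through 24, 25, 26). The C4–C5 bond and the O–C3 bond of the oxirane are cut. This is the convergent step: it divides the molecule into two pieces of similar size and makes the quaternary C4 and the oxirane from a ketone and a chloride. No alkene in a large ring then has to be epoxidised. The demand is addition to the ketone in the presence of a lactone and an acidic C3–H, on the ketone face fixed by the C3 chloride.

23 ⇒ 22 ⇒ 21 ⇒ 18 + 19 (through 20). The O7–Si bond, the C7–H bond and the C7–C8 bond are cut in turn. C7 is the only stereocentre of this piece and sits between an alkenyl and an alkyl group of very different size, so a catalytic ketone reduction can set it. The gain is two three-carbon commercial materials. The demand is a ketone synthesis from an acid chloride that stops at the ketone and keeps the primary bromide.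

17 ⇒ 16 ⇒ 14 (through 15). The C4–C18 bond and the C3–Cl bond are cut. Chlorine can only be placed enantioselectively next to an aldehyde, so C4 is taken back to the aldehyde level and the methyl is added afterwards. The gain is that C3 is set by a catalyst, independent of the lactone stereocentres. The demand is that the labile chloro aldehyde is used at once.

14 ⇒ 13 ⇒ 12. The C4 aldehyde is traced to a primary silyl ether, and the C1–H bond is cut to give a butenolide. C1 is the β-carbon of the lactone, so it can be set by hydride delivery to the ring face opposite the C14 substituent. The gain is the loss of one stereocentre and a flat five-membered ring. The demand is a conjugate reduction that leaves the terminal alkene alone.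

12 ⇒ 11 ⇒ 9 + 10. The O13–Si bond and then the C13–C14 bond are cut. C14 is the γ-carbon of the butenolide and therefore the nucleophilic end of a silyloxyfuran, and C13 is an aldehyde carbon, so one vinylogous aldol makes both stereocentres. The gain is the largest simplification of the lactone fragment. The demand is syn selectivity between C13 and C14 and Felkin selectivity relative to C12.

9 ⇒ 8 ⇒ 5 + 6 (through 7), and 5 ⇒ 4. The furan O–Si bond, the C1–C2 bond and the O–Si bond at C4 are cut. The C2–C4 chain is attached to a commercial bromobutenolide by hydroboration and cross-coupling. The primary triethylsilyl ether is chosen because it can later be oxidised directly to the aldehyde.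

10 ⇒ 3 ⇒ 2 ⇒ 1. The C11–C12 bond is cut after adjusting the oxidation level of C13. An auxiliary-controlled allylation of a propionyl imide sets C12 and brings in the terminal alkene C9=C10 in one operation. This is shorter than converting a 3-hydroxy-2-methylpropanoate, which would need protection and a separate chain extension at C11. The demand is that the α-methyl aldehyde 10 is not epimerised before use.

## Other disconnections considered

Alternative 1: The cut is C5–C6, paired with re-forming an O–C3 bond, which contracts the carbocycle to the 12-membered cyclic enol ether A1 (oxygen between C7 and C3, exocyclic C7=C6, isopropenyl on C3). In the forward direction, heating A1 would cause a Claisen rearrangement to A2, a 14-membered ring with the C7 ketone, the C8=C19 methylene and the (E)-C3=C4 alkene.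

- **In its favour:** the carbocycle arises by a unimolecular, concerted ring expansion from a ring that is easier to close, and the chair-like transition state should fix the alkene geometry. On ring formation without high dilution and on predictability of the C3–C4 geometry, this alternative is the equal or the better of the chosen plan.
- **Against it here:** A2 contains neither the oxirane nor the C7 stereocentre. Both would have to come from face-selective reactions on the macrocycle (epoxidation of C3=C4, 1,2-reduction of the enone), where control is uncertain. A2 also still needs acetonide and PMB removal, oxidation of C16, lactonisation, methylenation and acetylation. A1 is an acid-labile 2-alkoxy diene, and its C3 stereocentre is built only to be destroyed.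
- **Comparison:** the chosen plan sets C3, C4 and C7 in open chains, and its key step leaves fewer redox and protecting-group steps afterwards. Mechanistically, the pericyclic step is at least as reliable as a polar carbonyl addition.

Alternative 2: The cuts are O–C16 and C15–C16. In the forward direction the macrocyclic homopropargylic alcohol A3 (C14 hydroxyl, C1 ethynyl) would take up CO under PdCl2, SnCl2 and PPh3 to give the methylene lactone A4.

- **In its favour:** the lactone ring and its exocyclic alkene are made in one late operation from two robust groups, with no enolate chemistry. This replaces the three-stage methylenation of the chosen plan and is better on that point.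
- **Against it here:** A4 still has the C3=C4 alkene. The oxirane would come from a late epoxidation that must be face-selective on the macrocycle and chemoselective beside C8=C19. The cis relation of C1 and C14 must be set earlier as an open-chain pair carrying an alkyne, and the Lewis-acidic tin salt and CO pressure have to be tolerated by two silyl ethers.
- **Comparison:** on the lactone, the alternative is shorter. On the oxirane, the chosen plan is safer because C4 is made under control of an adjacent stereocentre and not of ring conformation. Overall step counts should be similar.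

Alternative 3: The cut is C2–C3. In the forward direction 9-BBN would add to the exocyclic C1=C2 alkene of the β-methylene lactone A5, and Pd(dppf)Cl2 would couple the C2 borane with the (E)-C3 iodoalkene to close the ring, giving A6.

- **In its favour:** it is the same reaction class as the ring closure of the chosen plan, so mechanistically it is its equal. The hydroboration would also set C1 (boron entering opposite to the C14 side chain) in the same operation as the macrocyclisation, which is better economy at that point.
- **Against it here:** A6 carries an alkene where the oxirane must be and a ketal where the methylene must be. A face-selective epoxidation of the macrocycle and a carbonyl olefination next to the C7 silyloxy stereocentre (risk of epimerisation) would follow.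
- **Comparison:** the chosen plan closes the ring at C8–C9, remote from all stereocentres, with oxirane and methylene precursor already in place. It needs fewer steps after ring closure but one more operation to set C1.

Key step: step 16

Remarks on the chemistry:
- Cembrane numbering (C1–C20) is used for all intermediates.
- For chlorine to enter at C3, the aldehyde that is chlorinated must be the C4 aldehyde (C2–C3–C4HO). An aldehyde at C3 would be chlorinated at C2. The route therefore chlorinates aldehyde 14 at C3 and adds the methyl group C18 to C4.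
- A2 is an α-methylene ketone with an isolated (E)-alkene. Its two C=C bonds are not both conjugated with C7=O, so it is an enone and not a cross-conjugated dienone.
- Assumption: (2R,5R)-2,5-diphenylpyrrolidine is taken to be the catalyst enantiomer that gives the (S)-chloride (the phenyl group beside the enamine carbon blocks one face). If a model aldehyde showed the opposite sense, the (2S,5S) catalyst would be used and nothing else would change.

## Route

Step 1
Reactants: 1 (4R)-4-benzyl-3-propanoyl-1,3-oxazolidin-2-one
Product: 2 (4R)-4-benzyl-3-[(2S)-2-methylpent-4-enoyl]-1,3-oxazolidin-2-one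
Conditions: NaN(SiMe3)2, THF, −78 °C; allyl iodide, −78 → −40 °C
Reagents that add atoms: allyl iodide, C=CCI
Why: Auxiliary-controlled enolate alkylation (Evans alkylation): the chelated Z-enolate is attacked on the face away from the benzyl group, which should set C12 as S and install C9–C11.

Step 2
Reactants: 2 (4R)-4-benzyl-3-[(2S)-2-methylpent-4-enoyl]-1,3-oxazolidin-2-one
Product: 3 (2S)-2-methylpent-4-en-1-ol
Conditions: LiBH4, MeOH (1 equiv), Et2O, 0 °C
Reagents that add atoms: none
Why: Reductive cleavage of the imide at the exocyclic carbonyl; C12 is not enolised under these conditions and the auxiliary is recovered.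

Step 3
Reactants: 4 prop-2-en-1-ol
Product: 5 triethyl(prop-2-en-1-yloxy)silane
Conditions: Et3SiCl, imidazole, CH2Cl2, 0 °C → rt
Reagents that add atoms: chlorotriethylsilane, CC[Si](Cl)(CC)CC
Why: Standard silylation; the primary triethylsilyl ether is chosen because step 10 can oxidise it directly to the aldehyde.

Step 4
Reactants: 5 triethyl(prop-2-en-1-yloxy)silane; 6 4-bromofuran-2(5H)-one
Product: 8 4-[3-(triethylsilyloxy)propyl]furan-2(5H)-one, via alkylborane 7 (not isolated)
Conditions: 9-BBN, THF, 0 °C → rt; then 6, Pd(dppf)Cl2 (5 mol%), K3PO4 (aq), DMF, rt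
Reagents that add atoms: none
Why: Anti-Markovnikov hydroboration followed by B-alkyl Suzuki–Miyaura coupling at the C–Br bond of a vinylogous acyl bromide, a good partner for oxidative addition; this forms C1–C2.

Step 5
Reactants: 8 4-[3-(triethylsilyloxy)propyl]furan-2(5H)-one
Product: 9 tert-butyldimethyl({4-[3-(triethylsilyloxy)propyl]furan-2-yl}oxy)silane
Conditions: t-BuMe2SiOTf, Et3N, CH2Cl2, 0 °C
Reagents that add atoms: tert-butyldimethylsilyl trifluoromethanesulfonate, CC(C)(C)[Si](C)(C)OS(=O)(=O)C(F)(F)F
Why: Soft enolisation at the γ-carbon (C14) gives the aromatic 2-silyloxyfuran, the nucleophile for the vinylogous aldol.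

Step 6
Reactants: 3 (2S)-2-methylpent-4-en-1-ol
Product: 10 (2S)-2-methylpent-4-enal
Conditions: PhI(OAc)2, TEMPO (10 mol%), CH2Cl2, rt; washed solution used directly
Reagents that add atoms: none
Why: Oxoammonium oxidation under base-free conditions should not epimerise C12; the volatile aldehyde is kept in CH2Cl2, the solvent of the next step.

Step 7
Reactants: 9 tert-butyldimethyl({4-[3-(triethylsilyloxy)propyl]furan-2-yl}oxy)silane; 10 (2S)-2-methylpent-4-enal
Product: 11 (5R)-5-[(1R,2S)-1-hydroxy-2-methylpent-4-en-1-yl]-4-[3-(triethylsilyloxy)propyl]furan-2(5H)-one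
Conditions: BF3·OEt2, CH2Cl2, −78 °C; aq NaHCO3
Reagents that add atoms: none
Why: Vinylogous Mukaiyama aldol reaction at the furan C5 (C14) forms C13–C14; Felkin–Anh attack on the BF3-bound aldehyde (allylic CH2 anti, nucleophile past H) should give the 12,13-syn relation, and the open transition state usual for silyloxyfurans should give the 13,14-syn (threo) relation.

Step 8
Reactants: 11 (5R)-5-[(1R,2S)-1-hydroxy-2-methylpent-4-en-1-yl]-4-[3-(triethylsilyloxy)propyl]furan-2(5H)-one
Product: 12 (5R)-5-[(1R,2S)-2-methyl-1-(triethylsilyloxy)pent-4-en-1-yl]-4-[3-(triethylsilyloxy)propyl]furan-2(5H)-one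
Conditions: Et3SiOTf, 2,6-lutidine, CH2Cl2, −78 °C
Reagents that add atoms: triethylsilyl trifluoromethanesulfonate, CC[Si](CC)(CC)OS(=O)(=O)C(F)(F)F
Why: Silylation of the hindered C13 alcohol stops acyl migration to a six-membered lactone; any primary alcohol freed by BF3 in step 7 is silylated again in the same operation.

Step 9
Reactants: 12 (5R)-5-[(1R,2S)-2-methyl-1-(triethylsilyloxy)pent-4-en-1-yl]-4-[3-(triethylsilyloxy)propyl]furan-2(5H)-one
Product: 13 (4S,5R)-5-[(1R,2S)-2-methyl-1-(triethylsilyloxy)pent-4-en-1-yl]-4-[3-(triethylsilyloxy)propyl]oxolan-2-one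
Conditions: Cu(OAc)2·H2O (5 mol%), 1,2-bis(diphenylphosphino)benzene (5 mol%), (EtO)2MeSiH, t-BuOH, toluene, rt
Reagents that add atoms: none
Why: Conjugate reduction by a phosphine-ligated CuH: hydride should reach C1 from the ring face opposite the bulky C14 substituent, placing the C2 chain cis to it; the unactivated terminal alkene does not react with this catalyst.

Step 10
Reactants: 13 (4S,5R)-5-[(1R,2S)-2-methyl-1-(triethylsilyloxy)pent-4-en-1-yl]-4-[3-(triethylsilyloxy)propyl]oxolan-2-one
Product: 14 (4S,5R)-5-[(1R,2S)-2-methyl-1-(triethylsilyloxy)pent-4-en-1-yl]-4-(3-oxopropyl)oxolan-2-one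
Conditions: (COCl)2, DMSO, CH2Cl2, −78 → −40 °C; Et3N, −78 °C → rt
Reagents that add atoms: none
Why: Swern oxidation applied directly to a primary triethylsilyl ether: the chlorosulfonium ion attacks the unhindered primary ether oxygen, silicon leaves as the chloride and the alkoxysulfonium ion collapses to the C4 aldehyde, while the hindered secondary C13 ether should stay.

Step 11
Reactants: 14 (4S,5R)-5-[(1R,2S)-2-methyl-1-(triethylsilyloxy)pent-4-en-1-yl]-4-(3-oxopropyl)oxolan-2-one
Product: 16 (4R,5R)-4-[(2S)-2-chloro-3-hydroxybutyl]-5-[(1R,2S)-2-methyl-1-(triethylsilyloxy)pent-4-en-1-yl]oxolan-2-one (both carbinol epimers), via α-chloro aldehyde 15 (not isolated)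
Conditions: NCS, (2R,5R)-2,5-diphenylpyrrolidine (10 mol%), CH2Cl2, 0 °C; pentane, filtration; then MeMgBr, Et2O/THF, −78 °C; aq NH4Cl
Reagents that add atoms: N-chlorosuccinimide, O=C1CCC(=O)N1Cl; methylmagnesium bromide, C[Mg]Br
Why: Enamine-catalysed α-chlorination: the C2-symmetric amine blocks one face of the enamine so that chlorine should enter C3 with S configuration under catalyst control; the chloro aldehyde is then taken cold into Grignard addition, which is faster at the aldehyde than at the lactone, and the C4 carbinol configuration is irrelevant because it is oxidised next.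

Step 12
Reactants: 16 (4R,5R)-4-[(2S)-2-chloro-3-hydroxybutyl]-5-[(1R,2S)-2-methyl-1-(triethylsilyloxy)pent-4-en-1-yl]oxolan-2-one
Product: 17 (4R,5R)-4-[(2S)-2-chloro-3-oxobutyl]-5-[(1R,2S)-2-methyl-1-(triethylsilyloxy)pent-4-en-1-yl]oxolan-2-one
Conditions: Dess–Martin periodinane, NaHCO3, CH2Cl2, 0 °C → rt
Reagents that add atoms: none
Why: Buffered periodinane oxidation is neutral and fast, so the C3 chloride next to the new ketone should keep its configuration.

Step 13
Reactants: 18 (1-bromoethenyl)trimethylsilane; 19 3-bromopropanoyl chloride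
Product: 21 5-bromo-2-(trimethylsilyl)pent-1-en-3-one, via Grignard reagent 20 (not isolated)
Conditions: Mg, THF, reflux; then added to 19, CuI (10 mol%), THF, −78 °C
Reagents that add atoms: none
Why: Copper-catalysed acylation of a Grignard reagent by an acid chloride; inverse addition at low temperature keeps the organometallic from adding to the ketone or removing HBr from it, and the product is used promptly.

Step 14
Reactants: 21 5-bromo-2-(trimethylsilyl)pent-1-en-3-one
Product: 22 (3S)-5-bromo-2-(trimethylsilyl)pent-1-en-3-ol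
Conditions: (R)-2-methyl-CBS-oxazaborolidine (20 mol%), catecholborane, toluene, −78 °C
Reagents that add atoms: none
Why: Corey–Bakshi–Shibata reduction: the α-silyl alkenyl group acts as the large substituent and the bromoethyl group as the small one, so the (R)-catalyst should deliver hydride to give the 7S alcohol; catecholborane at low temperature avoids hydroboration of the alkene.

Step 15
Reactants: 22 (3S)-5-bromo-2-(trimethylsilyl)pent-1-en-3-ol
Product: 23 {[(3S)-5-bromo-2-(trimethylsilyl)pent-1-en-3-yl]oxy}(tert-butyl)dimethylsilane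
Conditions: t-BuMe2SiOTf, 2,6-lutidine, CH2Cl2, −78 → 0 °C
Reagents that add atoms: tert-butyldimethylsilyl trifluoromethanesulfonate, CC(C)(C)[Si](C)(C)OS(=O)(=O)C(F)(F)F
Why: Silylation under non-nucleophilic conditions leaves the primary bromide untouched; the γ-silyloxy group cannot undergo β-elimination once the Grignard reagent is formed.

Step 16
Reactants: 23 {[(3S)-5-bromo-2-(trimethylsilyl)pent-1-en-3-yl]oxy}(tert-butyl)dimethylsilane; 17 (4R,5R)-4-[(2S)-2-chloro-3-oxobutyl]-5-[(1R,2S)-2-methyl-1-(triethylsilyloxy)pent-4-en-1-yl]oxolan-2-one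
Product: 27 (4S,5R)-4-({(2R,3R)-3-[(3S)-3-(tert-butyldimethylsilyloxy)-4-(trimethylsilyl)pent-4-en-1-yl]-3-methyloxiran-2-yl}methyl)-5-[(1R,2S)-2-methyl-1-(triethylsilyloxy)pent-4-en-1-yl]oxolan-2-one, via Grignard reagent 24 (not isolated), via organocerium reagent 25 (not isolated), via chlorohydrin 26 (not isolated)
Conditions: 23, Mg, THF, 40 °C; CeCl3, THF, −78 °C; 17, −78 °C; then MeOH, K2CO3, −78 → 0 °C
Reagents that add atoms: none
Why: Transmetalation of 24 with CeCl3 gives the weakly basic, oxophilic reagent 25, which should add to the C4 ketone of 17 (forming C4–C5) faster than it removes the C3 proton or attacks the lactone, because the α-chloro ketone is the most electrophilic carbonyl present. The closest known reaction type is the Cornforth-controlled addition of organometallic reagents to α-chloro carbonyl compounds followed by base closure of the chlorohydrin to an epoxide. In the reacting conformer the C3–Cl bond lies anti to C=O with the dipoles opposed, and C5 approaches along the Bürgi–Dunitz line past the C3 hydrogen and away from C2, which should give the (3S,4R) alkoxide of 26. The new stereocentre C4 is therefore set by 1,2-induction from the C3 chloride, and the stereocentres at C1 and C7 are too remote to interfere. Methanol destroys excess 25, and K2CO3 then lets the tertiary alkoxide displace chloride at C3 from the rear in a 3-exo-tet closure, which inverts C3 to R. The O–C4–C3–Cl arrangement needed for closure is the one favoured in the addition, so C2 and C5 end trans on the oxirane (3R,4R). The step needs ketone-over-lactone selectivity and addition-over-enolisation, both secured by the cerium reagent at −78 °C, and face selectivity, secured by the chloride. The silyl ethers, the vinylsilane and the terminal alkene are inert.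

Step 17
Reactants: 27 (4S,5R)-4-({(2R,3R)-3-[(3S)-3-(tert-butyldimethylsilyloxy)-4-(trimethylsilyl)pent-4-en-1-yl]-3-methyloxiran-2-yl}methyl)-5-[(1R,2S)-2-methyl-1-(triethylsilyloxy)pent-4-en-1-yl]oxolan-2-one
Product: 28 (4S,5R)-4-({(2R,3R)-3-[(3S)-3-(tert-butyldimethylsilyloxy)-4-iodopent-4-en-1-yl]-3-methyloxiran-2-yl}methyl)-5-[(1R,2S)-2-methyl-1-(triethylsilyloxy)pent-4-en-1-yl]oxolan-2-one
Conditions: NIS, 2,6-lutidine, (CF3)2CHOH/CH2Cl2, 0 °C
Reagents that add atoms: N-iodosuccinimide, O=C1CCC(=O)N1I
Why: Ipso-iododesilylation through a β-silyl cation; the vinylsilane is far more nucleophilic than the terminal alkene, and the lutidine buffer and short contact at 0 °C should protect the oxirane and the triethylsilyl ether.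

Step 18
Reactants: 28 (4S,5R)-4-({(2R,3R)-3-[(3S)-3-(tert-butyldimethylsilyloxy)-4-iodopent-4-en-1-yl]-3-methyloxiran-2-yl}methyl)-5-[(1R,2S)-2-methyl-1-(triethylsilyloxy)pent-4-en-1-yl]oxolan-2-one
Product: 30 (1S,3R,4R,7S,12S,13R,14R)-7-(tert-butyldimethylsilyloxy)-3,4-epoxy-13-(triethylsilyloxy)-17-norcembr-8(19)-en-16,14-olide, via alkylborane 29 (not isolated)
Conditions: 9-BBN, THF, rt; then slow addition to Pd(dppf)Cl2 (20 mol%), AsPh3, Cs2CO3, DMF/THF/H2O, 50 °C (1 mM)
Reagents that add atoms: none
Why: 9-BBN should add only to the monosubstituted C9=C10 alkene (the iodoalkene is hindered and electron-poor); zerovalent palladium then inserts into C8–I, the borate transfers C9 and reductive elimination closes the 14-membered ring at C8–C9 in an intramolecular B-alkyl Suzuki–Miyaura coupling, with no stereocentre involved.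

Step 19
Reactants: 30 (1S,3R,4R,7S,12S,13R,14R)-7-(tert-butyldimethylsilyloxy)-3,4-epoxy-13-(triethylsilyloxy)-17-norcembr-8(19)-en-16,14-olide
Product: 33 (1S,3R,4R,7S,12S,13R,14R)-7-(tert-butyldimethylsilyloxy)-3,4-epoxy-13-(triethylsilyloxy)cembra-8(19),15(17)-dien-16,14-olide, via Mannich base 31 (not isolated), via ammonium iodide 32 (not isolated)
Conditions: LiN(SiMe3)2, THF, −78 °C; Me2N=CH2+ I−, −78 → 0 °C; MeI, rt; aq NaHCO3, CH2Cl2, rt
Reagents that add atoms: N,N-dimethylmethaniminium iodide, C=[N+](C)C.[I-]
Why: The lactone enolate (C15 is the only acidic position) is aminomethylated in a Mannich reaction, the amine is quaternised and mild base eliminates trimethylamine (E1cB) to give the exocyclic alkene; C15 becomes sp2, so its configuration in 31 does not matter.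

Step 20
Reactants: 33 (1S,3R,4R,7S,12S,13R,14R)-7-(tert-butyldimethylsilyloxy)-3,4-epoxy-13-(triethylsilyloxy)cembra-8(19),15(17)-dien-16,14-olide
Product: 34 (1S,3R,4R,7S,12S,13R,14R)-7-(tert-butyldimethylsilyloxy)-3,4-epoxy-13-hydroxycembra-8(19),15(17)-dien-16,14-olide
Conditions: HF·pyridine, pyridine, THF, 0 °C
Reagents that add atoms: none
Why: Buffered fluoride removes a triethylsilyl ether much faster than a secondary tert-butyldimethylsilyl ether, and the excess pyridine should keep the oxirane from opening.

Step 21
Reactants: 34 (1S,3R,4R,7S,12S,13R,14R)-7-(tert-butyldimethylsilyloxy)-3,4-epoxy-13-hydroxycembra-8(19),15(17)-dien-16,14-olide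
Product: 35 (1S,3R,4R,7S,12S,13R,14R)-13-acetoxy-7-(tert-butyldimethylsilyloxy)-3,4-epoxycembra-8(19),15(17)-dien-16,14-olide
Conditions: Ac2O, pyridine, DMAP (cat.), CH2Cl2, 0 °C → rt
Reagents that add atoms: acetic anhydride, CC(=O)OC(C)=O
Why: Nucleophile-catalysed acylation of the only free hydroxyl group; the conditions are too mild to add to the methylene lactone or to move the lactone acyl group.

Step 22
Reactants: 35 (1S,3R,4R,7S,12S,13R,14R)-13-acetoxy-7-(tert-butyldimethylsilyloxy)-3,4-epoxycembra-8(19),15(17)-dien-16,14-olide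
Product: 36 (1S,3R,4R,7S,12S,13R,14R)-13-acetoxy-3,4-epoxy-7-hydroxycembra-8(19),15(17)-dien-16,14-olide
Conditions: HF·pyridine, pyridine, THF, 0 °C → rt
Reagents that add atoms: none
Why: Fluoride cleavage of the allylic silyl ether under buffered, non-basic conditions should leave acetate, oxirane and methylene lactone intact and release the C7 alcohol of the target.

## Compound list

1 | (4R)-4-benzyl-3-propanoyl-1,3-oxazolidin-2-one | CCC(=O)N1[C@H](Cc2ccccc2)COC1=O | starting material
2 | (4R)-4-benzyl-3-[(2S)-2-methylpent-4-enoyl]-1,3-oxazolidin-2-one | C=CC[C@H](C)C(=O)N1[C@H](Cc2ccccc2)COC1=O | intermediate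
3 | (2S)-2-methylpent-4-en-1-ol | C=CC[C@H](C)CO | intermediate
4 | prop-2-en-1-ol | C=CCO | starting material
5 | triethyl(prop-2-en-1-yloxy)silane | C=CCO[Si](CC)(CC)CC | intermediate
6 | 4-bromofuran-2(5H)-one | O=C1OCC(Br)=C1 | starting material
7 | 9-[3-(triethylsilyloxy)propyl]-9-borabicyclo[3.3.1]nonane | CC[Si](CC)(CC)OCCCB1C2CCCC1CCC2 | intermediate
8 | 4-[3-(triethylsilyloxy)propyl]furan-2(5H)-one | O=C1OCC(CCCO[Si](CC)(CC)CC)=C1 | intermediate
9 | tert-butyldimethyl({4-[3-(triethylsilyloxy)propyl]furan-2-yl}oxy)silane | CC[Si](CC)(CC)OCCCc1coc(O[Si](C)(C)C(C)(C)C)c1 | intermediate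
10 | (2S)-2-methylpent-4-enal | C=CC[C@H](C)C=O | intermediate
11 | (5R)-5-[(1R,2S)-1-hydroxy-2-methylpent-4-en-1-yl]-4-[3-(triethylsilyloxy)propyl]furan-2(5H)-one | C=CC[C@H](C)[C@@H](O)[C@@H]1OC(=O)C=C1CCCO[Si](CC)(CC)CC | intermediate
12 | (5R)-5-[(1R,2S)-2-methyl-1-(triethylsilyloxy)pent-4-en-1-yl]-4-[3-(triethylsilyloxy)propyl]furan-2(5H)-one | C=CC[C@H](C)[C@@H](O[Si](CC)(CC)CC)[C@@H]1OC(=O)C=C1CCCO[Si](CC)(CC)CC | intermediate
13 | (4S,5R)-5-[(1R,2S)-2-methyl-1-(triethylsilyloxy)pent-4-en-1-yl]-4-[3-(triethylsilyloxy)propyl]oxolan-2-one (cis lactone) | C=CC[C@H](C)[C@@H](O[Si](CC)(CC)CC)[C@@H]1OC(=O)C[C@@H]1CCCO[Si](CC)(CC)CC | intermediate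
14 | (4S,5R)-5-[(1R,2S)-2-methyl-1-(triethylsilyloxy)pent-4-en-1-yl]-4-(3-oxopropyl)oxolan-2-one | C=CC[C@H](C)[C@@H](O[Si](CC)(CC)CC)[C@@H]1OC(=O)C[C@@H]1CCC=O | intermediate
15 | (4R,5R)-4-[(2S)-2-chloro-3-oxopropyl]-5-[(1R,2S)-2-methyl-1-(triethylsilyloxy)pent-4-en-1-yl]oxolan-2-one | C=CC[C@H](C)[C@@H](O[Si](CC)(CC)CC)[C@@H]1OC(=O)C[C@@H]1C[C@H](Cl)C=O | intermediate
16 | (4R,5R)-4-[(2S)-2-chloro-3-hydroxybutyl]-5-[(1R,2S)-2-methyl-1-(triethylsilyloxy)pent-4-en-1-yl]oxolan-2-one (both carbinol epimers) | C=CC[C@H](C)[C@@H](O[Si](CC)(CC)CC)[C@@H]1OC(=O)C[C@@H]1C[C@H](Cl)C(C)O | intermediate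
17 | (4R,5R)-4-[(2S)-2-chloro-3-oxobutyl]-5-[(1R,2S)-2-methyl-1-(triethylsilyloxy)pent-4-en-1-yl]oxolan-2-one | C=CC[C@H](C)[C@@H](O[Si](CC)(CC)CC)[C@@H]1OC(=O)C[C@@H]1C[C@H](Cl)C(C)=O | intermediate
18 | (1-bromoethenyl)trimethylsilane | C=C(Br)[Si](C)(C)C | starting material
19 | 3-bromopropanoyl chloride | O=C(Cl)CCBr | starting material
20 | [1-(trimethylsilyl)ethenyl]magnesium bromide | C=C([Mg]Br)[Si](C)(C)C | intermediate
21 | 5-bromo-2-(trimethylsilyl)pent-1-en-3-one | C=C(C(=O)CCBr)[Si](C)(C)C | intermediate
22 | (3S)-5-bromo-2-(trimethylsilyl)pent-1-en-3-ol | BrCC[C@H](O)C(=C)[Si](C)(C)C | intermediate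
23 | {[(3S)-5-bromo-2-(trimethylsilyl)pent-1-en-3-yl]oxy}(tert-butyl)dimethylsilane | BrCC[C@H](O[Si](C)(C)C(C)(C)C)C(=C)[Si](C)(C)C | intermediate
24 | {(3S)-3-(tert-butyldimethylsilyloxy)-4-(trimethylsilyl)pent-4-en-1-yl}magnesium bromide | Br[Mg]CC[C@H](O[Si](C)(C)C(C)(C)C)C(=C)[Si](C)(C)C | intermediate
25 | dichloro{(3S)-3-(tert-butyldimethylsilyloxy)-4-(trimethylsilyl)pent-4-en-1-yl}cerium | Cl[Ce](Cl)CC[C@H](O[Si](C)(C)C(C)(C)C)C(=C)[Si](C)(C)C | intermediate
26 | (4R,5R)-4-[(2S,3R,6S)-6-(tert-butyldimethylsilyloxy)-2-chloro-3-hydroxy-3-methyl-7-(trimethylsilyl)oct-7-en-1-yl]-5-[(1R,2S)-2-methyl-1-(triethylsilyloxy)pent-4-en-1-yl]oxolan-2-one | C=CC[C@H](C)[C@@H](O[Si](CC)(CC)CC)[C@@H]1OC(=O)C[C@@H]1C[C@H](Cl)[C@](C)(O)CC[C@H](O[Si](C)(C)C(C)(C)C)C(=C)[Si](C)(C)C | intermediate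
27 | (4S,5R)-4-({(2R,3R)-3-[(3S)-3-(tert-butyldimethylsilyloxy)-4-(trimethylsilyl)pent-4-en-1-yl]-3-methyloxiran-2-yl}methyl)-5-[(1R,2S)-2-methyl-1-(triethylsilyloxy)pent-4-en-1-yl]oxolan-2-one | C=CC[C@H](C)[C@@H](O[Si](CC)(CC)CC)[C@@H]1OC(=O)C[C@@H]1C[C@H]1O[C@]1(C)CC[C@H](O[Si](C)(C)C(C)(C)C)C(=C)[Si](C)(C)C | intermediate
28 | (4S,5R)-4-({(2R,3R)-3-[(3S)-3-(tert-butyldimethylsilyloxy)-4-iodopent-4-en-1-yl]-3-methyloxiran-2-yl}methyl)-5-[(1R,2S)-2-methyl-1-(triethylsilyloxy)pent-4-en-1-yl]oxolan-2-one | C=CC[C@H](C)[C@@H](O[Si](CC)(CC)CC)[C@@H]1OC(=O)C[C@@H]1C[C@H]1O[C@]1(C)CC[C@H](O[Si](C)(C)C(C)(C)C)C(=C)I | intermediate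
29 | C9 B-alkyl-9-borabicyclo[3.3.1]nonane formed from 28 (terminal alkene hydroborated; all stereocentres as in 28) | C1CCC2CCCC1B2CCC[C@H](C)[C@@H](O[Si](CC)(CC)CC)[C@@H]1OC(=O)C[C@@H]1C[C@H]1O[C@]1(C)CC[C@H](O[Si](C)(C)C(C)(C)C)C(=C)I | intermediate
30 | (1S,3R,4R,7S,12S,13R,14R)-7-(tert-butyldimethylsilyloxy)-3,4-epoxy-13-(triethylsilyloxy)-17-norcembr-8(19)-en-16,14-olide | C=C1CCC[C@H](C)[C@@H](O[Si](CC)(CC)CC)[C@@H]2OC(=O)C[C@@H]2C[C@H]2O[C@]2(C)CC[C@@H]1O[Si](C)(C)C(C)(C)C | intermediate
31 | (1S,3R,4R,7S,12S,13R,14R)-7-(tert-butyldimethylsilyloxy)-17-(dimethylamino)-3,4-epoxy-13-(triethylsilyloxy)cembr-8(19)-en-16,14-olide (C15 epimers) | C=C1CCC[C@H](C)[C@@H](O[Si](CC)(CC)CC)[C@@H]2OC(=O)C(CN(C)C)[C@@H]2C[C@H]2O[C@]2(C)CC[C@@H]1O[Si](C)(C)C(C)(C)C | intermediate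
32 | N-methyl ammonium iodide of 31 (17-trimethylammonio compound; C15 epimers) | C=C1CCC[C@H](C)[C@@H](O[Si](CC)(CC)CC)[C@@H]2OC(=O)C(C[N+](C)(C)C)[C@@H]2C[C@H]2O[C@]2(C)CC[C@@H]1O[Si](C)(C)C(C)(C)C.[I-] | intermediate
33 | (1S,3R,4R,7S,12S,13R,14R)-7-(tert-butyldimethylsilyloxy)-3,4-epoxy-13-(triethylsilyloxy)cembra-8(19),15(17)-dien-16,14-olide | C=C1CCC[C@H](C)[C@@H](O[Si](CC)(CC)CC)[C@@H]2OC(=O)C(=C)[C@@H]2C[C@H]2O[C@]2(C)CC[C@@H]1O[Si](C)(C)C(C)(C)C | intermediate
34 | (1S,3R,4R,7S,12S,13R,14R)-7-(tert-butyldimethylsilyloxy)-3,4-epoxy-13-hydroxycembra-8(19),15(17)-dien-16,14-olide | C=C1CCC[C@H](C)[C@@H](O)[C@@H]2OC(=O)C(=C)[C@@H]2C[C@H]2O[C@]2(C)CC[C@@H]1O[Si](C)(C)C(C)(C)C | intermediate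
35 | (1S,3R,4R,7S,12S,13R,14R)-13-acetoxy-7-(tert-butyldimethylsilyloxy)-3,4-epoxycembra-8(19),15(17)-dien-16,14-olide | C=C1CCC[C@H](C)[C@@H](OC(C)=O)[C@@H]2OC(=O)C(=C)[C@@H]2C[C@H]2O[C@]2(C)CC[C@@H]1O[Si](C)(C)C(C)(C)C | intermediate
36 | (1S,3R,4R,7S,12S,13R,14R)-13-acetoxy-3,4-epoxy-7-hydroxycembra-8(19),15(17)-dien-16,14-olide (CNP0230083.1) | C=C1CCC[C@H](C)[C@@H](OC(C)=O)[C@@H]2OC(=O)C(=C)[C@@H]2C[C@H]2O[C@]2(C)CC[C@@H]1O | target

## Step count and least certain steps

Total step count: 22. Longest linear sequence: 16 steps (steps 1, 2, 6–12 and 16–22).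

**Step 16 (key step).** Most likely to go wrong:
- incomplete or reversed facial selectivity at C4, if conformers other than the chlorine-anti one react;
- proton transfer at C3 before addition, which would erode the chloride stereocentre;
- partial methanolysis of the lactone during the carbonate-induced closure.

Fallback, for the case that C5 is found to enter mainly from the C2 side: the two carbon groups are brought to C4 in the other order, so that the same intrinsic preference gives the required configuration. It sets out from α-chloro aldehyde 15 and organocerium reagent 25. Addition of 25 to 15 at −78 °C would give the secondary chlorohydrin F1 (an aldehyde is attacked faster than it is deprotonated). Dess–Martin oxidation would give the α-chloro ketone F2, and MeMgBr premixed with CeCl3 would then add the methyl group to C4. The route is rejoined at chlorohydrin 26, which is closed to 27 with K2CO3 in MeOH as in step 16.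

**Step 7.** Most likely to go wrong: insufficient face selectivity on the aldehyde, because the allylic CH2 and the methyl group on C12 differ little in size, and incomplete syn preference between C13 and C14, so that diastereomers of 11 form together.

Fallback, reagent control by an auxiliary-based syn-glycolate aldol; it sets out from aldehyde 10 and returns at butenolide 12:
- The glycolate imide (4S)-4-benzyl-3-{[(4-methoxybenzyl)oxy]acetyl}-1,3-oxazolidin-2-one F3 (from the commercial oxazolidinone and (4-methoxybenzyloxy)acetyl chloride) would be enolised with Bu2BOTf and Et3N and combined with 10 to give the syn aldol adduct F4.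
- Me3Al and MeNHOMe·HCl would give the hydroxy Weinreb amide F5, and Et3SiOTf the silyl ether F6.
- (3-Bromopropoxy)triethylsilane F7 (from 3-bromopropan-1-ol) would be converted with Mg into the Grignard reagent F8, which would add to F6 to give the ketone F9.
- DDQ would remove the PMB group to give the α-hydroxy ketone F10.
- Ph3P=C=C=O would acylate the C14 hydroxyl and close the ring by intramolecular Wittig reaction to 12.

**Step 11.** Most likely to go wrong: loss of configuration at C3, because α-chloro aldehydes enolise easily during filtration, in contact with the amine catalyst or on meeting the basic Grignard solution, together with partial attack of MeMgBr on the lactone.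

Fallback, acyl cross-coupling in place of carbonyl addition and re-oxidation; it sets out from α-chloro aldehyde 15 and returns at chloro ketone 17. The crude 15 would be oxidised at once under Pinnick conditions (NaClO2, NaH2PO4, 2-methylbut-2-ene) to the more robust α-chloro acid F11. 1-Chloro-N,N,2-trimethylprop-1-en-1-amine would convert it under neutral conditions into the acid chloride F12. MeZnCl with Pd(PPh3)4 (Negishi acylation) would then give 17 without any strongly basic reagent.

**Step 18.** Most likely to go wrong: intermolecular coupling to oligomers, protodeboronation of the alkylborane, or β-hydride elimination from the alkylpalladium intermediate outrunning the slow ring closure.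

Fallback, ring closure through an alkylzinc reagent; it sets out from vinyl iodide 28 and returns at macrocycle 30. Hydroboration with 9-BBN and oxidation with NaBO3 would give the primary alcohol F13, and I2, PPh3 and imidazole the primary iodide F14. Zinc dust with LiCl should insert into the alkyl C–I bond much faster than into the alkenyl C–I bond to give the alkylzinc iodide F15. This would be added slowly to Pd(dppf)Cl2 at high dilution for an intramolecular Negishi coupling at C8–C9.

**Step 10.** Most likely to go wrong: incomplete discrimination between the primary and the secondary triethylsilyl ether, leading to oxidation at C13 as well or to unreacted 13.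

Fallback, deprotection and oxidation as separate operations; it sets out from 13 and returns at 14. Pyridinium p-toluenesulfonate in MeOH/CH2Cl2 at 0 °C would cleave the unhindered primary silyl ether to give the alcohol F16, and Dess–Martin periodinane would oxidise it to 14.

## Further compounds

F1 | step 16 | (4R,5R)-4-[(2S,6S)-6-(tert-butyldimethylsilyloxy)-2-chloro-3-hydroxy-7-(trimethylsilyl)oct-7-en-1-yl]-5-[(1R,2S)-2-methyl-1-(triethylsilyloxy)pent-4-en-1-yl]oxolan-2-one (carbinol epimers) | C=CC[C@H](C)[C@@H](O[Si](CC)(CC)CC)[C@@H]1OC(=O)C[C@@H]1C[C@H](Cl)C(O)CC[C@H](O[Si](C)(C)C(C)(C)C)C(=C)[Si](C)(C)C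
F2 | step 16 | (4R,5R)-4-[(2S,6S)-6-(tert-butyldimethylsilyloxy)-2-chloro-3-oxo-7-(trimethylsilyl)oct-7-en-1-yl]-5-[(1R,2S)-2-methyl-1-(triethylsilyloxy)pent-4-en-1-yl]oxolan-2-one | C=CC[C@H](C)[C@@H](O[Si](CC)(CC)CC)[C@@H]1OC(=O)C[C@@H]1C[C@H](Cl)C(=O)CC[C@H](O[Si](C)(C)C(C)(C)C)C(=C)[Si](C)(C)C
F3 | step 7 | (4S)-4-benzyl-3-{[(4-methoxybenzyl)oxy]acetyl}-1,3-oxazolidin-2-one | COc1ccc(COCC(=O)N2[C@@H](Cc3ccccc3)COC2=O)cc1
F4 | step 7 | (4S)-4-benzyl-3-{(2S,3R,4S)-3-hydroxy-2-[(4-methoxybenzyl)oxy]-4-methylhept-6-enoyl}-1,3-oxazolidin-2-one | C=CC[C@H](C)[C@@H](O)[C@H](OCc1ccc(OC)cc1)C(=O)N1[C@@H](Cc2ccccc2)COC1=O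
F5 | step 7 | (2S,3R,4S)-3-hydroxy-N-methoxy-2-[(4-methoxybenzyl)oxy]-N,4-dimethylhept-6-enamide | C=CC[C@H](C)[C@@H](O)[C@H](OCc1ccc(OC)cc1)C(=O)N(C)OC
F6 | step 7 | (2S,3R,4S)-N-methoxy-2-[(4-methoxybenzyl)oxy]-N,4-dimethyl-3-(triethylsilyloxy)hept-6-enamide | C=CC[C@H](C)[C@@H](O[Si](CC)(CC)CC)[C@H](OCc1ccc(OC)cc1)C(=O)N(C)OC
F7 | step 7 | (3-bromopropoxy)triethylsilane | BrCCCO[Si](CC)(CC)CC
F8 | step 7 | [3-(triethylsilyloxy)propyl]magnesium bromide | Br[Mg]CCCO[Si](CC)(CC)CC
F9 | step 7 | (5S,6R,7S)-5-[(4-methoxybenzyl)oxy]-7-methyl-1,6-bis(triethylsilyloxy)dec-9-en-4-one | C=CC[C@H](C)[C@@H](O[Si](CC)(CC)CC)[C@H](OCc1ccc(OC)cc1)C(=O)CCCO[Si](CC)(CC)CC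
F10 | step 7 | (5S,6R,7S)-5-hydroxy-7-methyl-1,6-bis(triethylsilyloxy)dec-9-en-4-one | C=CC[C@H](C)[C@@H](O[Si](CC)(CC)CC)[C@H](O)C(=O)CCCO[Si](CC)(CC)CC
F11 | step 11 | (2S)-2-chloro-3-{(2R,3R)-2-[(1R,2S)-2-methyl-1-(triethylsilyloxy)pent-4-en-1-yl]-5-oxooxolan-3-yl}propanoic acid | C=CC[C@H](C)[C@@H](O[Si](CC)(CC)CC)[C@@H]1OC(=O)C[C@@H]1C[C@H](Cl)C(=O)O
F12 | step 11 | (2S)-2-chloro-3-{(2R,3R)-2-[(1R,2S)-2-methyl-1-(triethylsilyloxy)pent-4-en-1-yl]-5-oxooxolan-3-yl}propanoyl chloride | C=CC[C@H](C)[C@@H](O[Si](CC)(CC)CC)[C@@H]1OC(=O)C[C@@H]1C[C@H](Cl)C(=O)Cl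
F13 | step 18 | primary C9 alcohol from 28: (4S,5R)-4-({(2R,3R)-3-[(3S)-3-(tert-butyldimethylsilyloxy)-4-iodopent-4-en-1-yl]-3-methyloxiran-2-yl}methyl)-5-[(1R,2S)-5-hydroxy-2-methyl-1-(triethylsilyloxy)pentyl]oxolan-2-one | OCCC[C@H](C)[C@@H](O[Si](CC)(CC)CC)[C@@H]1OC(=O)C[C@@H]1C[C@H]1O[C@]1(C)CC[C@H](O[Si](C)(C)C(C)(C)C)C(=C)I
F14 | step 18 | primary C9 iodide: (4S,5R)-4-({(2R,3R)-3-[(3S)-3-(tert-butyldimethylsilyloxy)-4-iodopent-4-en-1-yl]-3-methyloxiran-2-yl}methyl)-5-[(1R,2S)-5-iodo-2-methyl-1-(triethylsilyloxy)pentyl]oxolan-2-one | ICCC[C@H](C)[C@@H](O[Si](CC)(CC)CC)[C@@H]1OC(=O)C[C@@H]1C[C@H]1O[C@]1(C)CC[C@H](O[Si](C)(C)C(C)(C)C)C(=C)I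
F15 | step 18 | C9 alkylzinc iodide derived from F14 (all stereocentres as in 28) | I[Zn]CCC[C@H](C)[C@@H](O[Si](CC)(CC)CC)[C@@H]1OC(=O)C[C@@H]1C[C@H]1O[C@]1(C)CC[C@H](O[Si](C)(C)C(C)(C)C)C(=C)I
F16 | step 10 | (4S,5R)-4-(3-hydroxypropyl)-5-[(1R,2S)-2-methyl-1-(triethylsilyloxy)pent-4-en-1-yl]oxolan-2-one | C=CC[C@H](C)[C@@H](O[Si](CC)(CC)CC)[C@@H]1OC(=O)C[C@@H]1CCCO
A1 | alternative 1 | 12-membered cyclic enol ether (oxygen between C7 and C3, exocyclic C7=C6 and C8=C19, isopropenyl on C3, C13/C14 acetonide, C16 PMB ether; C3 configuration left open) | C=C1CCC[C@H](C)[C@H]2OC(C)(C)O[C@@H]2[C@H](CCOCc2ccc(OC)cc2)CC(C(C)=C)OC1=C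
A2 | alternative 1 | 14-membered 8-methylene-7-ketone with isolated (E)-C3=C4 alkene, C13/C14 acetonide and C16 PMB ether | C=C1CCC[C@H](C)[C@H]2OC(C)(C)O[C@@H]2[C@H](CCOCc3ccc(OC)cc3)C/C=C(\C)CCC1=O
A3 | alternative 2 | macrocyclic homopropargylic alcohol (C14 hydroxyl, C1 ethynyl, (E)-C3=C4, C13 triethylsilyl ether, C7 tert-butyldimethylsilyl ether) | C=C1CCC[C@H](C)[C@@H](O[Si](CC)(CC)CC)[C@H](O)[C@H](C#C)C/C=C(\C)CC[C@@H]1O[Si](C)(C)C(C)(C)C
A4 | alternative 2 | macrocyclic α-methylene-γ-butyrolactone with (E)-C3=C4 alkene | C=C1CCC[C@H](C)[C@@H](O[Si](CC)(CC)CC)[C@@H]2OC(=O)C(=C)[C@@H]2C/C=C(\C)CC[C@@H]1O[Si](C)(C)C(C)(C)C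
A5 | alternative 3 | open-chain β-methylene lactone carrying the (E)-C3 iodoalkene and the C8 dimethyl ketal | I/C=C(\C)CC[C@H](O[Si](C)(C)C(C)(C)C)C(OC)(OC)CCC[C@H](C)[C@@H](O[Si](CC)(CC)CC)[C@@H]1OC(=O)CC1=C
A6 | alternative 3 | 14-membered carbocycle with cis lactone, (E)-C3=C4 alkene and C8 dimethyl ketal | COC1(OC)CCC[C@H](C)[C@@H](O[Si](CC)(CC)CC)[C@@H]2OC(=O)C[C@@H]2C/C=C(\C)CC[C@@H]1O[Si](C)(C)C(C)(C)C
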